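**Retrosynthetic overview**
- The target is unveiled by one hydrogenation that turns an isopropenyl group into the isopropyl group and removes four benzyl groups.
- The isopropenyl group comes from a methyl ketone, itself from ozonolysis of an (E)-but-2-en-2-yl group (the two-carbon remnant of the chirality donor).
- Key disconnection: the syncarpyl C–CH bond, made by a [3,3] Claisen rearrangement of an O-allyl enol ether of syncarpic acid with 1,3-chirality transfer from a C–O stereocentre.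
- The enol ether comes from Mitsunobu inversion of an (R,E)-aryl allylic alcohol, built by carboalumination/Negishi coupling of (R)-but-3-yn-2-ol with a tribenzylated aryl iodide (from 2,4,6-trihydroxytoluene by acylation, iodination, benzylation).
- Rings: both six-membered rings are bought intact (arene and triketone); no ring is formed. The single stereocentre is created in the Claisen step under control of the purchased carbinol centre.

Assumption: syncarpic acid and (R)-but-3-yn-2-ol are bought as catalogue chemicals.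

**Step 1**
Reactants: 1 2-methylbenzene-1,3,5-triol; 2 2-methylpropanoyl chloride
Product: 3 1-(2,4,6-trihydroxy-3-methylphenyl)-2-methylpropan-1-one
Conditions: AlCl3 (4 equiv), PhNO2, 60 °C; aq. HCl work-up
Reagents that add atoms: none
Why: Friedel–Crafts acylation of a highly activated arene whose two free positions are equivalent, so one monoketone forms and the ketone deactivates the ring against a second acylation.

**Step 2**
Reactants: 3
Product: 4 1-(2,4,6-trihydroxy-3-iodo-5-methylphenyl)-2-methylpropan-1-one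
Conditions: NIS (1.05 equiv), MeCN, 0 °C, dark
Reagents that add atoms: N-iodosuccinimide, O=C1CCC(=O)N1I
Why: Electrophilic aromatic iodination at the only free, strongly activated ring position, which also blocks C-benzylation in the next step.

**Step 3**
Reactants: 4
Product: 5 1-[2,4,6-tris(benzyloxy)-3-iodo-5-methylphenyl]-2-methylpropan-1-one
Conditions: BnBr (3.6 equiv), K2CO3 (5 equiv), DMF, 60 °C
Reagents that add atoms: benzyl bromide, BrCc1ccccc1
Why: Williamson ether synthesis in which only O-alkylation is possible, with heating to overcome the hydrogen-bonded ortho hydroxyls.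

**Step 4**
Reactants: 5; 6 (R)-but-3-yn-2-ol
Product: 9 1-{2,4,6-tris(benzyloxy)-3-[(1E,3R)-3-hydroxy-2-methylbut-1-en-1-yl]-5-methylphenyl}-2-methylpropan-1-one, via alkenylalane 7 (not isolated), via alkenylzinc chloride 8 (not isolated)
Conditions: 6 (1.5 equiv), AlMe3 (4 equiv), Cp2ZrCl2 (0.3 equiv), CH2Cl2, 0 °C to rt; then ZnCl2 (1.5 equiv), 5, Pd(P(t-Bu)3)2 (5 mol %), THF, 45 °C; aq. HCl work-up
Reagents that add atoms: trimethylaluminium, C[Al](C)C
Why: Negishi zirconium-catalysed carboalumination adds CH3 (internal) and Al (terminal) syn across the alkyne, and Al-to-Zn transmetalation followed by Negishi cross-coupling with retention gives the (E)-trisubstituted alkene while the bought (R) carbinol centre is untouched.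

**Step 5**
Reactants: 9; 10 syncarpic acid (2,2,4,4-tetramethylcyclohexane-1,3,5-trione, reacting as its enol)
Product: 11 5-{[(2S,3E)-4-{2,4,6-tris(benzyloxy)-3-methyl-5-(2-methylpropanoyl)phenyl}-3-methylbut-3-en-2-yl]oxy}-2,2,6,6-tetramethylcyclohex-4-ene-1,3-dione
Conditions: 10 (1.5 equiv), PPh3, DIAD, toluene, −20 °C to rt
Reagents that add atoms: none
Why: Mitsunobu reaction in which the acidic enol (pKa about 5) is O-alkylated by SN2 displacement of the alkoxyphosphonium ion with inversion, so the (R)-alcohol gives the (S)-enol ether.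

**Step 6**
Reactants: 11
Product: 14 5-(benzyloxy)-4-[(1S,2E)-2-methyl-1-{2,4,6-tris(benzyloxy)-3-methyl-5-(2-methylpropanoyl)phenyl}but-2-en-1-yl]-2,2,6,6-tetramethylcyclohex-4-ene-1,3-dione, via triketone tautomer 12 (not isolated), via enol 13 (not isolated)
Conditions: o-xylene (0.05 M), 140 °C, sealed tube; cool; then DMF, Cs2CO3, BnBr, rt
Reagents that add atoms: benzyl bromide, BrCc1ccccc1
Why: Claisen rearrangement ([3,3]-sigmatropic) through a chair transition state with the carbinol methyl pseudo-equatorial forms the C–C bond suprafacially across the (E)-allyl unit, transferring the (S) C–O centre into the new (S) C–C centre with an (E)-alkene; the enol is then O-benzylated, and any (Z)-isomer (which carries the opposite configuration) is removed here by chromatography.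

**Step 7**
Reactants: 14
Product: 16 5-(benzyloxy)-4-[(1S)-2-oxo-1-{2,4,6-tris(benzyloxy)-3-methyl-5-(2-methylpropanoyl)phenyl}propyl]-2,2,6,6-tetramethylcyclohex-4-ene-1,3-dione, via ozonide 15 (not isolated)
Conditions: O3, CH2Cl2, −78 °C (Sudan Red 7B endpoint); then Me2S, −78 °C to rt
Reagents that add atoms: ozone, [O-][O+]=O
Why: Ozonolysis selects the unconjugated trisubstituted alkene over the push-pull vinylogous ester and the acyl-deactivated arene, and the neutral reductive work-up leaves the adjacent stereocentre untouched.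

**Step 8**
Reactants: 16
Product: 17 5-(benzyloxy)-4-[(1S)-2-methyl-1-{2,4,6-tris(benzyloxy)-3-methyl-5-(2-methylpropanoyl)phenyl}prop-2-en-1-yl]-2,2,6,6-tetramethylcyclohex-4-ene-1,3-dione
Conditions: Zn, CH2Br2, TiCl4, THF/CH2Cl2, 0 °C to rt
Reagents that add atoms: dibromomethane, BrCBr
Why: Takai–Lombardo methylenation is non-basic, so the enolisable methyl ketone is olefinated without epimerising the alpha stereocentre, while the other three carbonyls are too hindered or deactivated to react.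

**Step 9**
Reactants: 17
Product: 18 5-hydroxy-4-[(1S)-2-methyl-1-{2,4,6-trihydroxy-3-methyl-5-(2-methylpropanoyl)phenyl}propyl]-2,2,6,6-tetramethylcyclohex-4-ene-1,3-dione (target)
Conditions: H2 (1 atm), Pd/C, EtOAc/EtOH, rt
Reagents that add atoms: none
Why: Catalytic hydrogenation saturates the 1,1-disubstituted alkene to isopropyl and hydrogenolysis cleaves the four benzyl groups under neutral conditions that do not open a retro-Michael racemisation path.

**Compound list**
1 | 2-methylbenzene-1,3,5-triol | Cc1c(O)cc(O)cc1O | starting material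
2 | 2-methylpropanoyl chloride | CC(C)C(Cl)=O | starting material
3 | 1-(2,4,6-trihydroxy-3-methylphenyl)-2-methylpropan-1-one | Cc1c(O)cc(O)c(C(=O)C(C)C)c1O | intermediate
4 | 1-(2,4,6-trihydroxy-3-iodo-5-methylphenyl)-2-methylpropan-1-one | Cc1c(O)c(I)c(O)c(C(=O)C(C)C)c1O | intermediate
5 | 1-[2,4,6-tris(benzyloxy)-3-iodo-5-methylphenyl]-2-methylpropan-1-one | Cc1c(OCc2ccccc2)c(I)c(OCc2ccccc2)c(C(=O)C(C)C)c1OCc1ccccc1 | intermediate
6 | (R)-but-3-yn-2-ol | C[C@@H](O)C#C | starting material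
7 | {(1E,3R)-3-[(dimethylalumanyl)oxy]-2-methylbut-1-en-1-yl}(dimethyl)alumane | C[C@@H](O[Al](C)C)/C(C)=C/[Al](C)C | intermediate (not isolated)
8 | chloro{(1E,3R)-3-[(dimethylalumanyl)oxy]-2-methylbut-1-en-1-yl}zinc | C[C@@H](O[Al](C)C)/C(C)=C/[Zn]Cl | intermediate (not isolated)
9 | 1-{2,4,6-tris(benzyloxy)-3-[(1E,3R)-3-hydroxy-2-methylbut-1-en-1-yl]-5-methylphenyl}-2-methylpropan-1-one | C[C@@H](O)/C(C)=C/c1c(OCc2ccccc2)c(C)c(OCc2ccccc2)c(C(=O)C(C)C)c1OCc1ccccc1 | intermediate
10 | syncarpic acid (2,2,4,4-tetramethylcyclohexane-1,3,5-trione) | CC1(C)C(=O)CC(=O)C(C)(C)C1=O | starting material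
11 | 5-{[(2S,3E)-4-{2,4,6-tris(benzyloxy)-3-methyl-5-(2-methylpropanoyl)phenyl}-3-methylbut-3-en-2-yl]oxy}-2,2,6,6-tetramethylcyclohex-4-ene-1,3-dione | C[C@H](OC1=CC(=O)C(C)(C)C(=O)C1(C)C)/C(C)=C/c1c(OCc2ccccc2)c(C)c(OCc2ccccc2)c(C(=O)C(C)C)c1OCc1ccccc1 | intermediate
12 | 2-[(1S,2E)-2-methyl-1-{2,4,6-tris(benzyloxy)-3-methyl-5-(2-methylpropanoyl)phenyl}but-2-en-1-yl]-4,4,6,6-tetramethylcyclohexane-1,3,5-trione | C/C=C(\C)[C@@H](c1c(OCc2ccccc2)c(C)c(OCc2ccccc2)c(C(=O)C(C)C)c1OCc1ccccc1)C1C(=O)C(C)(C)C(=O)C(C)(C)C1=O | intermediate (not isolated)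
13 | 5-hydroxy-4-[(1S,2E)-2-methyl-1-{2,4,6-tris(benzyloxy)-3-methyl-5-(2-methylpropanoyl)phenyl}but-2-en-1-yl]-2,2,6,6-tetramethylcyclohex-4-ene-1,3-dione | C/C=C(\C)[C@@H](c1c(OCc2ccccc2)c(C)c(OCc2ccccc2)c(C(=O)C(C)C)c1OCc1ccccc1)C1=C(O)C(C)(C)C(=O)C(C)(C)C1=O | intermediate (not isolated)
14 | 5-(benzyloxy)-4-[(1S,2E)-2-methyl-1-{2,4,6-tris(benzyloxy)-3-methyl-5-(2-methylpropanoyl)phenyl}but-2-en-1-yl]-2,2,6,6-tetramethylcyclohex-4-ene-1,3-dione | C/C=C(\C)[C@@H](c1c(OCc2ccccc2)c(C)c(OCc2ccccc2)c(C(=O)C(C)C)c1OCc1ccccc1)C1=C(OCc2ccccc2)C(C)(C)C(=O)C(C)(C)C1=O | intermediate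
15 | secondary ozonide of 14 (3,5-dimethyl-1,2,4-trioxolan-3-yl in place of the butenyl group; trioxolane carbons unassigned, mixture) | CC1OOC(C)(O1)[C@@H](c1c(OCc2ccccc2)c(C)c(OCc2ccccc2)c(C(=O)C(C)C)c1OCc1ccccc1)C1=C(OCc2ccccc2)C(C)(C)C(=O)C(C)(C)C1=O | intermediate (not isolated)
16 | 5-(benzyloxy)-4-[(1S)-2-oxo-1-{2,4,6-tris(benzyloxy)-3-methyl-5-(2-methylpropanoyl)phenyl}propyl]-2,2,6,6-tetramethylcyclohex-4-ene-1,3-dione | CC(=O)[C@@H](c1c(OCc2ccccc2)c(C)c(OCc2ccccc2)c(C(=O)C(C)C)c1OCc1ccccc1)C1=C(OCc2ccccc2)C(C)(C)C(=O)C(C)(C)C1=O | intermediate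
17 | 5-(benzyloxy)-4-[(1S)-2-methyl-1-{2,4,6-tris(benzyloxy)-3-methyl-5-(2-methylpropanoyl)phenyl}prop-2-en-1-yl]-2,2,6,6-tetramethylcyclohex-4-ene-1,3-dione | C=C(C)[C@@H](c1c(OCc2ccccc2)c(C)c(OCc2ccccc2)c(C(=O)C(C)C)c1OCc1ccccc1)C1=C(OCc2ccccc2)C(C)(C)C(=O)C(C)(C)C1=O | intermediate
18 | 5-hydroxy-4-[(1S)-2-methyl-1-{2,4,6-trihydroxy-3-methyl-5-(2-methylpropanoyl)phenyl}propyl]-2,2,6,6-tetramethylcyclohex-4-ene-1,3-dione | Cc1c(O)c(C(=O)C(C)C)c(O)c([C@@H](C2=C(O)C(C)(C)C(=O)C(C)(C)C2=O)C(C)C)c1O | target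

**Totals**
Total step count: 9. Longest linear sequence: 9 steps (1 to 18); 6 and 10 are bought.

**Three steps most likely to fail, each with a fallback**

Step 6. The [3,3] shift has to form a very congested bond at 140 °C and must beat elimination and ionisation of the allylic enol ether, which would erode the chirality transfer. Fallback: exchange the roles of the two rings so that the same product arises from an aromatic Claisen rearrangement that forms the C–aryl bond instead. Setting out from 10, iodination with NIS gives 5-hydroxy-4-iodo-2,2,6,6-tetramethylcyclohex-4-ene-1,3-dione F3, and O-benzylation (BnBr, Ag2CO3) gives 5-(benzyloxy)-4-iodo-2,2,6,6-tetramethylcyclohex-4-ene-1,3-dione F4. Carboalumination of bought (S)-but-3-yn-2-ol F5 (AlMe3, Cp2ZrCl2) and Negishi coupling with F4 (ZnCl2, Pd(PPh3)4) give the (1E,3S)-hydroxybutenyl enol ether F6. Mitsunobu reaction of F6 with the para hydroxyl of phenol 3 (inversion) gives the (1E,3R)-aryl ether F7. Aromatic Claisen rearrangement of F7 (toluene, 110 °C) to the free ortho position gives the (1S,2E)-triphenol F8, and tribenzylation (BnBr, Cs2CO3, DMF) comes back to the route at 14.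

Step 4. The one-pot carboalumination and cross-coupling meets a di-ortho-substituted aryl iodide, and methyl transfer from aluminium can compete. Fallback: reverse the polarity and couple two isolated partners. Setting out from 6, carboalumination and iodinolysis (AlMe3, Cp2ZrCl2; then I2) give (2R,3E)-4-iodo-3-methylbut-3-en-2-ol F1. Setting out from 5, iodine–magnesium exchange (i-PrMgCl·LiCl, THF, −40 °C) and trapping with 2-isopropoxy-4,4,5,5-tetramethyl-1,3,2-dioxaborolane give the aryl pinacol boronate F2. Suzuki–Miyaura coupling of F1 with F2 (Pd(OAc)2, SPhos, K3PO4, THF/H2O, 50 °C) comes back to the route at 9.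

Step 8. The ketone is hindered and easily enolised, so methylenation may stall or epimerise the neighbouring centre. Fallback: a two-stage Peterson olefination. Setting out from 16, addition of Me3SiCH2Li/CeCl3 (non-basic organocerium, THF, −78 °C) gives the β-hydroxysilane F9 as a mixture of carbinol epimers, and elimination with aqueous HF in MeCN comes back to the route at 17.

**Further compounds**
F1 | step 4 | (2R,3E)-4-iodo-3-methylbut-3-en-2-ol | C[C@@H](O)/C(C)=C/I
F2 | step 4 | 1-[2,4,6-tris(benzyloxy)-3-methyl-5-(4,4,5,5-tetramethyl-1,3,2-dioxaborolan-2-yl)phenyl]-2-methylpropan-1-one | Cc1c(OCc2ccccc2)c(B2OC(C)(C)C(C)(C)O2)c(OCc2ccccc2)c(C(=O)C(C)C)c1OCc1ccccc1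
F3 | step 6 | 5-hydroxy-4-iodo-2,2,6,6-tetramethylcyclohex-4-ene-1,3-dione | OC1=C(I)C(=O)C(C)(C)C(=O)C1(C)C
F4 | step 6 | 5-(benzyloxy)-4-iodo-2,2,6,6-tetramethylcyclohex-4-ene-1,3-dione | IC1=C(OCc2ccccc2)C(C)(C)C(=O)C(C)(C)C1=O
F5 | step 6 | (S)-but-3-yn-2-ol (bought) | C[C@H](O)C#C
F6 | step 6 | 5-(benzyloxy)-4-[(1E,3S)-3-hydroxy-2-methylbut-1-en-1-yl]-2,2,6,6-tetramethylcyclohex-4-ene-1,3-dione | C[C@H](O)/C(C)=C/C1=C(OCc2ccccc2)C(C)(C)C(=O)C(C)(C)C1=O
F7 | step 6 | 5-(benzyloxy)-4-{(1E,3R)-3-[3,5-dihydroxy-2-methyl-4-(2-methylpropanoyl)phenoxy]-2-methylbut-1-en-1-yl}-2,2,6,6-tetramethylcyclohex-4-ene-1,3-dione | C[C@@H](Oc1cc(O)c(C(=O)C(C)C)c(O)c1C)/C(C)=C/C1=C(OCc2ccccc2)C(C)(C)C(=O)C(C)(C)C1=O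
F8 | step 6 | 5-(benzyloxy)-4-[(1S,2E)-2-methyl-1-{2,4,6-trihydroxy-3-methyl-5-(2-methylpropanoyl)phenyl}but-2-en-1-yl]-2,2,6,6-tetramethylcyclohex-4-ene-1,3-dione | C/C=C(\C)[C@@H](c1c(O)c(C)c(O)c(C(=O)C(C)C)c1O)C1=C(OCc2ccccc2)C(C)(C)C(=O)C(C)(C)C1=O
F9 | step 8 | 5-(benzyloxy)-4-[(1S)-2-hydroxy-2-methyl-1-{2,4,6-tris(benzyloxy)-3-methyl-5-(2-methylpropanoyl)phenyl}-3-(trimethylsilyl)propyl]-2,2,6,6-tetramethylcyclohex-4-ene-1,3-dione (carbinol epimers) | CC(O)(C[Si](C)(C)C)[C@@H](c1c(OCc2ccccc2)c(C)c(OCc2ccccc2)c(C(=O)C(C)C)c1OCc1ccccc1)C1=C(OCc2ccccc2)C(C)(C)C(=O)C(C)(C)C1=O
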